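**Retrosynthetic overview**

1. Numbering follows the target: five-membered ring C1(OAc)–C2–C3(OH, iPr)–C4(H)–C10(CH3), seven-membered ring C4–C5(OAr)–C6–C7(CH3)=C8–C9–C10; β is the face of the C10 methyl.
2. The strategy rests on the C4–C10 fusion bond: with H-4 anti to the C10 methyl and an oxygen on the neighbouring C5, it is the footprint of a 1,2-shift of C10 from a C5 carbinol carbon to C4. Cutting it backwards gives a cis-decalin (ring A: C1–C5, C10; ring B: C5–C10) 3β,4β,5β-triol 4-mesylate.
3. After the shift the C3 tertiary hydroxyl steers both carbonyl reductions (C5, then C1 after unmasking); C5 aroylation, C1 acetylation and phenol release finish the route.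
4. The triol comes from hydroxyl-directed osmylation of a C4=C5 alkene next to the C3 carbinol, which is made by isopropyl addition to a 4β-phenylthio 3-ketone and sulfoxide elimination.
5. Ring order: ring A from (R)-carvone (as (R)-5-acetoxy-2-methylcyclohexenone), ring B by Diels–Alder reaction with isoprene, then both six-membered rings become the five- and seven-membered rings in one step.

Key step: step 11

Remark on the chemistry: C1 is kept at the ketone level (ethylene ketal) through the key step, because a C1 carbinol cannot be set reliably on the cis-decalone and an axial 1α-ether would turn the isopropyl nucleophile to the wrong face of C3; after ring contraction the C3 hydroxyl delivers hydride to C1.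

**Route**

Step 1
Reactants: 1 (R)-(−)-carvone
Product: 3 (R)-5-acetoxy-2-methylcyclohex-2-en-1-one, via methoxy hydroperoxide 2 (not isolated)
Conditions: O3, CH2Cl2/MeOH, −78 °C; then Ac2O, Et3N, DMAP (cat.), 0 °C → rt
Reagents that add atoms: ozone ([O-][O+]=O); methanol (CO)
Why: Ozone cleaves the electron-rich 1,1-disubstituted alkene in preference to the enone, methanol traps the carbonyl oxide, and acetylation of the hydroperoxide triggers a Criegee rearrangement in which the ring carbon migrates to oxygen with retention, so the carvone stereocentre becomes the acetoxy carbon unchanged.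

Step 2
Reactants: 3 (R)-5-acetoxy-2-methylcyclohex-2-en-1-one; 4 isoprene
Product: 5 cis-fused 3β-acetoxy-7,10β-dimethyl-5βH-decal-7-en-1-one
Conditions: EtAlCl2 (0.5 equiv), toluene, −20 °C → rt
Reagents that add atoms: none
Why: Lewis-acid-catalysed Diels–Alder reaction in which the single ketone dictates the para orientation (methyl on C7), suprafacial addition gives the cis fusion, and the diene adds to the enone face anti to the acetoxy group, setting C10 (methyl β) and C5 (H β).

Step 3
Reactants: 5 cis-fused 3β-acetoxy-7,10β-dimethyl-5βH-decal-7-en-1-one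
Product: 6 3β-acetoxy-1,1-ethylenedioxy-7,10β-dimethyl-5βH-cis-decal-7-ene
Conditions: TMSOCH2CH2OTMS, TMSOTf (cat.), CH2Cl2, −78 → −20 °C
Reagents that add atoms: 1,2-bis(trimethylsilyloxy)ethane (C[Si](C)(C)OCCO[Si](C)(C)C)
Why: Noyori ketalisation under aprotic low-temperature conditions masks the C1 ketone without β-elimination of the acetate, and no stereocentre is formed.

Step 4
Reactants: 6 3β-acetoxy-1,1-ethylenedioxy-7,10β-dimethyl-5βH-cis-decal-7-ene
Product: 7 1,1-ethylenedioxy-7,10β-dimethyl-5βH-cis-decal-7-en-3β-ol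
Conditions: K2CO3 (cat.), MeOH, 0 °C → rt
Reagents that add atoms: none
Why: Base-catalysed transesterification frees the C3 alcohol, and with C1 ketalised no enolisable carbonyl is left to expel the β-oxygen.

Step 5
Reactants: 7 1,1-ethylenedioxy-7,10β-dimethyl-5βH-cis-decal-7-en-3β-ol
Product: 8 1,1-ethylenedioxy-7,10β-dimethyl-5βH-cis-decal-7-en-3-one
Conditions: Pr4N[RuO4] (cat.), NMO, 4 Å MS, CH2Cl2, rt
Reagents that add atoms: none
Why: Ley–Griffith oxidation converts the secondary alcohol into the C3 ketone under neutral conditions that spare the ketal and the trisubstituted alkene.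

Step 6
Reactants: 8 1,1-ethylenedioxy-7,10β-dimethyl-5βH-cis-decal-7-en-3-one
Product: 10 1,1-ethylenedioxy-7,10β-dimethyl-4β-phenylthio-5βH-cis-decal-7-en-3-one, via lithium enolate 9 (not isolated)
Conditions: LiN(iPr)2, THF, −78 °C; then PhSO2SPh, −78 °C
Reagents that add atoms: S-phenyl benzenethiosulfonate (O=S(=O)(Sc1ccccc1)c1ccccc1)
Why: Kinetic deprotonation takes place at C4, away from the neopentyl C2 methylene next to the spiro-ketal, and Trost sulfenylation of the enolate on the convex β-face (anti to the axial C9 methylene) gives the equatorial 4β-sulfide, cis to H-5 and also the thermodynamic epimer.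

Step 7
Reactants: 10 1,1-ethylenedioxy-7,10β-dimethyl-4β-phenylthio-5βH-cis-decal-7-en-3-one
Product: 11 1,1-ethylenedioxy-3α-isopropyl-7,10β-dimethyl-4β-phenylthio-5βH-cis-decal-7-en-3β-ol
Conditions: iPrMgCl, CeCl3, THF, −78 → 0 °C
Reagents that add atoms: isopropylmagnesium chloride (CC(C)[Mg]Cl)
Why: Organocerium 1,2-addition (Imamoto conditions) limits enolisation, and in the chair with sulfide and C10 methyl equatorial the β-axial ketal oxygen on C1 blocks the axial trajectory, so the bulky nucleophile enters equatorially from the α-face and sets C3 with hydroxyl β and isopropyl α.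

Step 8
Reactants: 11 1,1-ethylenedioxy-3α-isopropyl-7,10β-dimethyl-4β-phenylthio-5βH-cis-decal-7-en-3β-ol
Product: 13 1,1-ethylenedioxy-3α-isopropyl-7,10β-dimethyldecala-4,7-dien-3β-ol, via sulfoxide 12 (not isolated)
Conditions: mCPBA (1.0 equiv), CH2Cl2, −78 °C; then toluene, 110 °C
Reagents that add atoms: none
Why: Sulfur is oxidised far faster than the ring alkene, and thermal syn-elimination of the sulfoxide (Trost dehydrosulfenylation) can only use the cis 5β-hydrogen because C3 carries none, so the C4=C5 alkene forms regiospecifically.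

Step 9
Reactants: 13 1,1-ethylenedioxy-3α-isopropyl-7,10β-dimethyldecala-4,7-dien-3β-ol
Product: 15 1,1-ethylenedioxy-3α-isopropyl-7,10β-dimethyl-cis-decal-7-ene-3β,4β,5β-triol, via osmate ester 14 (not isolated)
Conditions: OsO4 (1.05 equiv), TMEDA, CH2Cl2, −78 °C; then aq. Na2SO3, THF, 60 °C
Reagents that add atoms: osmium tetroxide (O=[Os](=O)(=O)=O)
Why: Donohoe hydrogen-bond-directed dihydroxylation, in which the C3 hydroxyl binds the OsO4·TMEDA complex and delivers it to the β-face of the adjacent C4=C5 alkene in preference to the remote C7=C8 alkene, sets C4 and C5 with both oxygens β (cis ring fusion) before the osmate ester is cleaved.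

Step 10
Reactants: 15 1,1-ethylenedioxy-3α-isopropyl-7,10β-dimethyl-cis-decal-7-ene-3β,4β,5β-triol
Product: 16 1,1-ethylenedioxy-3α-isopropyl-7,10β-dimethyl-cis-decal-7-ene-3β,4β,5β-triol 4-methanesulfonate
Conditions: MsCl, pyridine, DMAP (cat.), CH2Cl2, 0 °C
Reagents that add atoms: methanesulfonyl chloride (CS(=O)(=O)Cl)
Why: Sulfonylation takes the only secondary hydroxyl (equatorial C4–OH) and leaves the two tertiary alcohols untouched, with no change at any stereocentre.

Step 11
Reactants: 16 1,1-ethylenedioxy-3α-isopropyl-7,10β-dimethyl-cis-decal-7-ene-3β,4β,5β-triol 4-methanesulfonate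
Product: 17 1,1-ethylenedioxy-3β-hydroxy-3α-isopropyl-7,10β-dimethyl-4αH-trans-hydroazul-7-en-5-one
Conditions: KOtBu (1.2 equiv), THF/t-BuOH, 0 °C → rt
Reagents that add atoms: none
Why: KOtBu deprotonates the C5 tertiary hydroxyl, and the alkoxide pushes while the C5–C10 ring bond, antiperiplanar to the equatorial C4 mesylate in the chair of ring A (isopropyl, mesylate and C10 methyl equatorial, C3 and C5 hydroxyls axial), migrates to C4 in a concerted 1,2-shift that expels mesylate and leaves the C5 ketone. The closest known reaction type is the base-induced pinacol-type (semipinacol) rearrangement of cyclic 1,2-diol monosulfonates, used to turn cis-decalins into hydroazulenones. The five-membered ring C1–C2–C3–C4–C10 closes by contraction of ring A through the new C4–C10 bond, and the seven-membered ring C4–C5–C6–C7–C8–C9–C10 arises by one-carbon expansion of ring B as C4 is inserted between C5 and C10. C4 is the only new stereocentre: C10 enters from the side opposite the β-mesylate (inversion), so H-4 ends α and anti to the C10 methyl (trans fusion), while C10 migrates with retention. The step needs migration of C10 (C5 alkoxide) to outrun migration of C2 (C3 alkoxide): C10 is fully substituted and its shift relieves the vicinal quaternary congestion, C2 is a methylene deactivated by the two ketal oxygens on C1, and no oxygen stands anti to the mesylate, so epoxide closure cannot compete.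

Step 12
Reactants: 17 1,1-ethylenedioxy-3β-hydroxy-3α-isopropyl-7,10β-dimethyl-4αH-trans-hydroazul-7-en-5-one
Product: 18 1,1-ethylenedioxy-3α-isopropyl-7,10β-dimethyl-4αH-trans-hydroazul-7-ene-3β,5α-diol
Conditions: Me4N[BH(OAc)3], MeCN/AcOH, −20 °C
Reagents that add atoms: none
Why: Evans–Saksena reduction, in which the C3 hydroxyl exchanges onto boron and hydride is delivered intramolecularly to the β-face of the C5 ketone, gives the 5α-alcohol anti to the 3β-hydroxyl.

Step 13
Reactants: 19 4-hydroxybenzoic acid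
Product: 21 4-(allyloxy)benzoic acid, via potassium 4-(allyloxy)benzoate 20 (not isolated)
Conditions: KOH, allyl bromide, EtOH/H2O, reflux; then aq. HCl
Reagents that add atoms: allyl bromide (C=CCBr)
Why: Williamson ether synthesis on the dianion, whose phenoxide is far more nucleophilic than the carboxylate, followed by acidification to the free acid.

Step 14
Reactants: 18 1,1-ethylenedioxy-3α-isopropyl-7,10β-dimethyl-4αH-trans-hydroazul-7-ene-3β,5α-diol; 21 4-(allyloxy)benzoic acid
Product: 22 5α-[4-(allyloxy)benzoyloxy]-1,1-ethylenedioxy-3α-isopropyl-7,10β-dimethyl-4αH-trans-hydroazul-7-en-3β-ol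
Conditions: DCC, DMAP (cat.), CH2Cl2, rt
Reagents that add atoms: none
Why: Steglich esterification acylates the secondary C5 hydroxyl, while the hindered tertiary C3 hydroxyl does not react.

Step 15
Reactants: 22 5α-[4-(allyloxy)benzoyloxy]-1,1-ethylenedioxy-3α-isopropyl-7,10β-dimethyl-4αH-trans-hydroazul-7-en-3β-ol
Product: 23 5α-[4-(allyloxy)benzoyloxy]-3β-hydroxy-3α-isopropyl-7,10β-dimethyl-4αH-trans-hydroazul-7-en-1-one
Conditions: TsOH·H2O (cat.), THF/H2O, rt
Reagents that add atoms: water (O)
Why: Mild acid-catalysed hydrolysis of the dioxolane releases the C1 ketone, and the aryl ester, allyl ether and tertiary alcohol tolerate catalytic sulfonic acid at room temperature.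

Step 16
Reactants: 23 5α-[4-(allyloxy)benzoyloxy]-3β-hydroxy-3α-isopropyl-7,10β-dimethyl-4αH-trans-hydroazul-7-en-1-one
Product: 24 5α-[4-(allyloxy)benzoyloxy]-3α-isopropyl-7,10β-dimethyl-4αH-trans-hydroazul-7-ene-1α,3β-diol
Conditions: Me4N[BH(OAc)3], MeCN/AcOH, −20 → 0 °C
Reagents that add atoms: none
Why: A second Evans–Saksena reduction, in which the boron-bound C3 hydroxyl reaches across the cyclopentane and delivers hydride to the β-face of C1, makes the new C1 hydroxyl α, trans to the C10 methyl and anti to the 3β-hydroxyl.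

Step 17
Reactants: 24 5α-[4-(allyloxy)benzoyloxy]-3α-isopropyl-7,10β-dimethyl-4αH-trans-hydroazul-7-ene-1α,3β-diol
Product: 25 1α-acetoxy-5α-[4-(allyloxy)benzoyloxy]-3α-isopropyl-7,10β-dimethyl-4αH-trans-hydroazul-7-en-3β-ol
Conditions: Ac2O, pyridine, DMAP (cat.), CH2Cl2, 0 °C → rt
Reagents that add atoms: acetic anhydride (CC(=O)OC(C)=O)
Why: DMAP-catalysed acetylation takes the secondary C1 alcohol, the tertiary C3 alcohol being too hindered to acylate under these conditions.

Step 18
Reactants: 25 1α-acetoxy-5α-[4-(allyloxy)benzoyloxy]-3α-isopropyl-7,10β-dimethyl-4αH-trans-hydroazul-7-en-3β-ol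
Product: 26 1α-acetoxy-5α-(4-hydroxybenzoyloxy)-3α-isopropyl-7,10β-dimethyl-4αH-trans-hydroazul-7-en-3β-ol (CNP0275279.1)
Conditions: Pd(PPh3)4 (cat.), morpholine, THF, rt
Reagents that add atoms: none
Why: Tsuji–Trost deallylation, in which zerovalent palladium ionises the aryl allyl ether and morpholine captures the allyl fragment, releases the phenol without touching the two esters or the ring alkene.

**Compound list**

1 | (R)-(−)-carvone | CC1=CC[C@H](CC1=O)C(C)=C | starting material
2 | (5R)-5-(1-hydroperoxy-1-methoxyethyl)-2-methylcyclohex-2-en-1-one (both side-chain epimers) | CC1=CC[C@H](CC1=O)C(C)(OC)OO | intermediate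
3 | (R)-5-acetoxy-2-methylcyclohex-2-en-1-one | CC1=CC[C@H](CC1=O)OC(C)=O | intermediate
4 | isoprene | CC(=C)C=C | starting material
5 | cis-fused 3β-acetoxy-7,10β-dimethyl-5βH-decal-7-en-1-one | O=C1C[C@H](OC(C)=O)C[C@H]2CC(C)=CC[C@@]12C | intermediate
6 | 3β-acetoxy-1,1-ethylenedioxy-7,10β-dimethyl-5βH-cis-decal-7-ene | O1CCOC12C[C@H](OC(C)=O)C[C@H]3CC(C)=CC[C@@]23C | intermediate
7 | 1,1-ethylenedioxy-7,10β-dimethyl-5βH-cis-decal-7-en-3β-ol | O1CCOC12C[C@H](O)C[C@H]3CC(C)=CC[C@@]23C | intermediate
8 | 1,1-ethylenedioxy-7,10β-dimethyl-5βH-cis-decal-7-en-3-one | O1CCOC12CC(=O)C[C@H]3CC(C)=CC[C@@]23C | intermediate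
9 | lithium C3=C4 enolate of 8 | O1CCOC12CC(O[Li])=C[C@H]3CC(C)=CC[C@@]23C | intermediate
10 | 1,1-ethylenedioxy-7,10β-dimethyl-4β-phenylthio-5βH-cis-decal-7-en-3-one | O1CCOC12CC(=O)[C@H](Sc4ccccc4)[C@H]3CC(C)=CC[C@@]23C | intermediate
11 | 1,1-ethylenedioxy-3α-isopropyl-7,10β-dimethyl-4β-phenylthio-5βH-cis-decal-7-en-3β-ol | O1CCOC12C[C@@](O)(C(C)C)[C@H](Sc4ccccc4)[C@H]3CC(C)=CC[C@@]23C | intermediate
12 | 4β-phenylsulfinyl analogue of 11 (both sulfur epimers) | O1CCOC12C[C@@](O)(C(C)C)[C@H](S(=O)c4ccccc4)[C@H]3CC(C)=CC[C@@]23C | intermediate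
13 | 1,1-ethylenedioxy-3α-isopropyl-7,10β-dimethyldecala-4,7-dien-3β-ol | O1CCOC12C[C@@](O)(C(C)C)C=C3CC(C)=CC[C@@]23C | intermediate
14 | TMEDA-chelated dioxo-osmium glycolate spanning O4 and O5 of triol 15 (osmate ester) | O1CCOC12C[C@@](O)(C(C)C)[C@@H]3O[Os-2]4(=O)(=O)([N+](C)(C)CC[N+]4(C)C)O[C@@]35CC(C)=CC[C@@]25C | intermediate
15 | 1,1-ethylenedioxy-3α-isopropyl-7,10β-dimethyl-cis-decal-7-ene-3β,4β,5β-triol | O1CCOC12C[C@@](O)(C(C)C)[C@H](O)[C@@]3(O)CC(C)=CC[C@@]23C | intermediate
16 | 4-methanesulfonate of triol 15 (key-step precursor) | O1CCOC12C[C@@](O)(C(C)C)[C@H](OS(C)(=O)=O)[C@@]3(O)CC(C)=CC[C@@]23C | intermediate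
17 | 1,1-ethylenedioxy-3β-hydroxy-3α-isopropyl-7,10β-dimethyl-4αH-trans-hydroazul-7-en-5-one (key-step product) | O1CCOC12C[C@@](O)(C(C)C)[C@@H]3C(=O)CC(C)=CC[C@@]23C | intermediate
18 | 1,1-ethylenedioxy-3α-isopropyl-7,10β-dimethyl-4αH-trans-hydroazul-7-ene-3β,5α-diol | O1CCOC12C[C@@](O)(C(C)C)[C@@H]3[C@@H](O)CC(C)=CC[C@@]23C | intermediate
19 | 4-hydroxybenzoic acid | OC(=O)c1ccc(O)cc1 | starting material
20 | potassium 4-(allyloxy)benzoate | [K+].[O-]C(=O)c1ccc(OCC=C)cc1 | intermediate
21 | 4-(allyloxy)benzoic acid | OC(=O)c1ccc(OCC=C)cc1 | intermediate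
22 | 5α-[4-(allyloxy)benzoyloxy]-1,1-ethylenedioxy-3α-isopropyl-7,10β-dimethyl-4αH-trans-hydroazul-7-en-3β-ol | O1CCOC12C[C@@](O)(C(C)C)[C@@H]3[C@@H](OC(=O)c4ccc(OCC=C)cc4)CC(C)=CC[C@@]23C | intermediate
23 | 5α-[4-(allyloxy)benzoyloxy]-3β-hydroxy-3α-isopropyl-7,10β-dimethyl-4αH-trans-hydroazul-7-en-1-one | O=C1C[C@@](O)(C(C)C)[C@@H]2[C@@H](OC(=O)c3ccc(OCC=C)cc3)CC(C)=CC[C@@]12C | intermediate
24 | 5α-[4-(allyloxy)benzoyloxy]-3α-isopropyl-7,10β-dimethyl-4αH-trans-hydroazul-7-ene-1α,3β-diol | O[C@H]1C[C@@](O)(C(C)C)[C@@H]2[C@@H](OC(=O)c3ccc(OCC=C)cc3)CC(C)=CC[C@@]12C | intermediate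
25 | 1α-acetoxy-5α-[4-(allyloxy)benzoyloxy]-3α-isopropyl-7,10β-dimethyl-4αH-trans-hydroazul-7-en-3β-ol | CC(=O)O[C@H]1C[C@@](O)(C(C)C)[C@@H]2[C@@H](OC(=O)c3ccc(OCC=C)cc3)CC(C)=CC[C@@]12C | intermediate
26 | 1α-acetoxy-5α-(4-hydroxybenzoyloxy)-3α-isopropyl-7,10β-dimethyl-4αH-trans-hydroazul-7-en-3β-ol (CNP0275279.1) | CC(=O)O[C@H]1C[C@@](O)(C(C)C)[C@@H]2[C@@H](OC(=O)c3ccc(O)cc3)CC(C)=CC[C@@]12C | target

**Totals**

Total step count: 18. Longest linear sequence: 17 steps (steps 1–12 and 14–18, from carvone 1 to target 26).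

**Steps most likely to fail**

Step 11 (key step). What may go wrong: the C3 alkoxide forms alongside the C5 alkoxide and can trigger a competing shift of C2 from C3 to C4, and the β-alkoxide of the product can open by retro-aldol cleavage under the basic conditions. Fallback: take the C3 hydroxyl out of play before the shift. The fallback sets out from osmate ester 14, generated as in step 9 but not cleaved. TBSOTf and 2,6-lutidine are added to the cold solution to silylate the free C3 hydroxyl, giving the 3-O-TBS osmate ester F1. Aqueous Na2SO3 then releases the 3-O-TBS 4β,5β-diol F2, and MsCl/pyridine gives the 3-O-TBS 4-mesylate F3. KOtBu can now form only the C5 alkoxide and gives the 3-O-TBS hydroazulenone F4, which has no free β-hydroxyl. Bu4NF buffered with AcOH removes the silyl group, and the route is rejoined at 17.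

Step 9. What may go wrong: osmylation of the less hindered C7=C8 alkene competes with the directed attack on the hindered C4=C5 alkene (loss of chemoselectivity), or the reagent is delivered to the wrong face. Fallback: mask the ring B alkene for the duration of the osmylation. Setting out from 13, pyridinium tribromide (1 equiv, CH2Cl2, −78 °C) adds bromine to the accessible C7=C8 bond only, giving the 7,8-dibromide F5. OsO4/TMEDA then finds a single alkene and forms the dibromo osmate ester F6, and sulfite cleavage gives the dibromo triol F7. Zinc dust in AcOH/EtOH regenerates the C7=C8 alkene, and the route is rejoined at 15.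

Step 7. What may go wrong: enolisation of the acidic α-sulfenyl ketone and β-hydride transfer from the branched organometallic compete with carbonyl addition, returning ketone or giving the reduced secondary alcohol. Fallback: use an sp2 nucleophile without β-hydrogen and saturate it afterwards. Setting out from 10, isopropenylmagnesium bromide with CeCl3 adds in the same equatorial sense to give the 3α-isopropenyl carbinol F8. Diimide (2-nitrobenzenesulfonylhydrazide, Et3N, CH2Cl2, rt) reduces the 1,1-disubstituted alkene in preference to the trisubstituted ring alkene and leaves the sulfide alone, and the route is rejoined at 11.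

**Further compounds**

F1 | step 11 | 3-O-TBS ether of osmate ester 14 | O1CCOC12C[C@@](O[Si](C)(C)C(C)(C)C)(C(C)C)[C@@H]3O[Os-2]4(=O)(=O)([N+](C)(C)CC[N+]4(C)C)O[C@@]35CC(C)=CC[C@@]25C
F2 | step 11 | 3β-(tert-butyldimethylsilyloxy)-1,1-ethylenedioxy-3α-isopropyl-7,10β-dimethyl-cis-decal-7-ene-4β,5β-diol | O1CCOC12C[C@@](O[Si](C)(C)C(C)(C)C)(C(C)C)[C@H](O)[C@@]3(O)CC(C)=CC[C@@]23C
F3 | step 11 | 4-methanesulfonate of F2 | O1CCOC12C[C@@](O[Si](C)(C)C(C)(C)C)(C(C)C)[C@H](OS(C)(=O)=O)[C@@]3(O)CC(C)=CC[C@@]23C
F4 | step 11 | 3β-(tert-butyldimethylsilyloxy)-1,1-ethylenedioxy-3α-isopropyl-7,10β-dimethyl-4αH-trans-hydroazul-7-en-5-one | O1CCOC12C[C@@](O[Si](C)(C)C(C)(C)C)(C(C)C)[C@@H]3C(=O)CC(C)=CC[C@@]23C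
F5 | step 9 | 7,8-dibromo-1,1-ethylenedioxy-3α-isopropyl-7,10β-dimethyldecal-4-en-3β-ol | O1CCOC12C[C@@](O)(C(C)C)C=C3CC(C)(Br)C(Br)C[C@@]23C
F6 | step 9 | TMEDA-chelated dioxo-osmium 4β,5β-glycolate of F7 | O1CCOC12C[C@@](O)(C(C)C)[C@@H]3O[Os-2]4(=O)(=O)([N+](C)(C)CC[N+]4(C)C)O[C@@]35CC(C)(Br)C(Br)C[C@@]25C
F7 | step 9 | 7,8-dibromo-1,1-ethylenedioxy-3α-isopropyl-7,10β-dimethyl-cis-decalin-3β,4β,5β-triol | O1CCOC12C[C@@](O)(C(C)C)[C@H](O)[C@@]3(O)CC(C)(Br)C(Br)C[C@@]23C
F8 | step 7 | 1,1-ethylenedioxy-3α-isopropenyl-7,10β-dimethyl-4β-phenylthio-5βH-cis-decal-7-en-3β-ol | O1CCOC12C[C@@](O)(C(C)=C)[C@H](Sc4ccccc4)[C@H]3CC(C)=CC[C@@]23C
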